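**Retrosynthetic overview**
1. Ring C (butenolide) is made last: alkyne ester 15 + (Z)-3-iodo-2-methylacrylic acid 19 by tandem Sonogashira coupling/5-exo-dig lactonisation, forming the same O–C bond as the presumed biosynthetic lactonisation. Ester 15 comes from alcohol 14, and 14 from spiro enone 12 (CBS reduction).
2. Key step: spiro enone 12 from acyclic dienynone 9 in one Lewis-acid cascade that copies the presumed viscidane pathway: cationic closure of ring A, cation–olefin spirocyclisation (ring B), then a 1,5-hydride shift from the ring CH2 to the side-chain cation.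
3. Dienynone 9 from (S)-β-citronellene 1, which supplies the methyl-bearing ring stereocentre: Wacker oxidation, ozonolysis, (Z)-iodo-olefination/Sonogashira, then enol triflate → allylsilane → acylation.
4. Ring order: A (cyclohexenone) then B (spiro cyclopentane), both in step 8; C (butenolide) in step 13.

Assumption: (S)-β-citronellene is used in high enantiomeric purity; locants C1–C10 and C2' in the text follow the spiro[4.5]decane names (C1 = CH–CH3, C4 = CH bearing the side chain, C5 = spiro carbon, C7 = C–O, C2' = side-chain stereocentre).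

**Step 1**
Reactants: 1 (3S)-3,7-dimethylocta-1,6-diene [(S)-β-citronellene]
Product: 2 (3S)-3,7-dimethyloct-6-en-2-one
Conditions: PdCl2 (10 mol%), CuCl (1 equiv, reoxidised by O2), O2 (1 atm), DMF/H2O 7:1, rt
Reagents that add atoms: water, O
Why: Tsuji–Wacker oxidation converts only the monosubstituted alkene (Markovnikov) into the methyl ketone and leaves the trisubstituted alkene and the chiral-pool stereocentre untouched.

**Step 2**
Reactants: 2 (3S)-3,7-dimethyloct-6-en-2-one
Product: 4 (4S)-4-methyl-5-oxohexanal, via secondary ozonide 3 (not isolated)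
Conditions: O3, CH2Cl2, −78 °C; then PPh3, −78 °C to rt
Reagents that add atoms: ozone, [O-][O+]=O
Why: ozonolysis with reductive work-up cleaves the only remaining C=C under neutral, cold conditions that do not enolise the α-methyl ketone.

**Step 3**
Reactants: 4 (4S)-4-methyl-5-oxohexanal
Product: 5 (3S,6Z)-7-iodo-3-methyloct-6-en-2-one
Conditions: EtPPh3I, n-BuLi, THF, 20 °C; I2, −78 °C; NaN(SiMe3)2, −20 °C; then 4, −78 °C
Reagents that add atoms: ethyltriphenylphosphonium iodide, CC[P+](c1ccccc1)(c1ccccc1)c1ccccc1.[I-]; iodine, II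
Why: Stork–Zhao-type Wittig olefination with the α-iodo ylide attacks the aldehyde far faster than the ketone at −78 °C and gives the (Z)-2-iodoalkene (iodine cis to the chain) under kinetic control.

**Step 4**
Reactants: 5 (3S,6Z)-7-iodo-3-methyloct-6-en-2-one
Product: 6 (3S,6Z)-3,7-dimethyl-9-(trimethylsilyl)non-6-en-8-yn-2-one
Conditions: HC≡CSiMe3, PdCl2(PPh3)2 (3 mol%), CuI (6 mol%), Et3N, THF, rt
Reagents that add atoms: ethynyltrimethylsilane, C#C[Si](C)(C)C
Why: Sonogashira coupling proceeds with retention of alkene geometry, so the alkyne ends cis to the chain, which is the (Z)-enyne needed for the C2' configuration in step 8.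

**Step 5**
Reactants: 6 (3S,6Z)-3,7-dimethyl-9-(trimethylsilyl)non-6-en-8-yn-2-one
Product: 7 (3S,6Z)-3,7-dimethyl-9-(trimethylsilyl)nona-1,6-dien-8-yn-2-yl trifluoromethanesulfonate
Conditions: KN(SiMe3)2, PhNTf2, THF, −78 °C
Reagents that add atoms: N-phenylbis(trifluoromethanesulfonimide), O=S(=O)(N(c1ccccc1)S(=O)(=O)C(F)(F)F)C(F)(F)F
Why: kinetic deprotonation by the hindered amide occurs at the methyl group, so the enol triflate forms on the CH3 side and the stereocentre is never enolised.

**Step 6**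
Reactants: 7 (3S,6Z)-3,7-dimethyl-9-(trimethylsilyl)nona-1,6-dien-8-yn-2-yl trifluoromethanesulfonate
Product: 8 trimethyl[(3S,6Z)-3,7-dimethyl-2-methylidene-9-(trimethylsilyl)non-6-en-8-yn-1-yl]silane
Conditions: Me3SiCH2MgCl, Pd(PPh3)4 (5 mol%), THF, 0 °C to rt
Reagents that add atoms: (trimethylsilyl)methylmagnesium chloride, C[Si](C)(C)C[Mg]Cl
Why: Kumada–Corriu coupling of the vinyl triflate gives the 2-substituted allylsilane; the silylated enyne is inert to the Grignard reagent.

**Step 7**
Reactants: 8 trimethyl[(3S,6Z)-3,7-dimethyl-2-methylidene-9-(trimethylsilyl)non-6-en-8-yn-1-yl]silane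
Product: 9 (6S,9Z)-2,6,10-trimethyl-5-methylidene-12-(trimethylsilyl)dodeca-1,9-dien-11-yn-3-one
Conditions: CH2=C(CH3)COCl (1.05 equiv), TiCl4 (1.05 equiv), CH2Cl2, −78 °C, 10 min; cold aq. NaHCO3
Reagents that add atoms: methacryloyl chloride, C=C(C)C(Cl)=O
Why: Lewis-acid acylation of the allylsilane (SE2', Hosomi–Sakurai-type) occurs at the =CH2 terminus with loss of the silyl group and gives the skipped isopropenyl ketone regiospecifically; the allylsilane is far more nucleophilic than the enyne or the alkynylsilane.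

**Step 8**
Reactants: 9 (6S,9Z)-2,6,10-trimethyl-5-methylidene-12-(trimethylsilyl)dodeca-1,9-dien-11-yn-3-one
Product: 12 (1S,4R,5S)-1,8-dimethyl-4-[(2S)-4-(trimethylsilyl)but-3-yn-2-yl]spiro[4.5]dec-8-en-7-one, via cyclohexyl cation 10 (not isolated), via spiro propargyl cation 11 (not isolated)
Conditions: MeAlCl2 (2.2 equiv), CH2Cl2 (0.01 M), −78 to −30 °C; aq. NaHCO3
Reagents that add atoms: none
Why: Proposed new method: MeAlCl2 makes the isopropenyl ketone a β-cation equivalent that is attacked by the CH2 end of the 1,1-disubstituted alkene (6-endo conjugate Prins closure of ring A) to give tertiary cation 10 with an aluminium enolate; 10 is trapped 5-exo by the (Z)-enyne through a chair-like transition state with the C1 methyl pseudo-equatorial (ring B, C4 trans to C1); in spiro cation 11, the epimer with the cationic carbon over C10H2 undergoes a suprafacial 1,5-hydride shift from C9–H (allylic to the enolate, six-membered transition state) onto the face of the propargylic cation fixed by the (Z)-enyne, which sets C2' as (S) and unveils the C8=C9 enone; only this spiro epimer has a hydridic C–H in reach, so C5 is fixed by the termination itself; closest known reaction types are alkylaluminium-halide-induced conjugate addition of alkenes to enones with hydride shifts in the zwitterion, spirocyclisation of bisabolyl-type cations to acoranes, and hydride abstraction from the allylic position of enol derivatives by carbocations.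

**Step 9**
Reactants: 12 (1S,4R,5S)-1,8-dimethyl-4-[(2S)-4-(trimethylsilyl)but-3-yn-2-yl]spiro[4.5]dec-8-en-7-one
Product: 14 (1S,4R,5S,7S)-4-[(2S)-but-3-yn-2-yl]-1,8-dimethylspiro[4.5]dec-8-en-7-ol, via silylated allylic alcohol 13 (not isolated)
Conditions: (R)-2-methyl-CBS-oxazaborolidine (20 mol%), catecholborane (1.5 equiv), toluene, −78 °C; then MeOH, K2CO3 (cat.), rt
Reagents that add atoms: none
Why: CBS reduction gives reagent-controlled 1,2-hydride delivery (the α-methylvinyl side acts as the large group, so the (R)-catalyst gives the 7S alcohol) without touching the alkyne, and the methanolic carbonate work-up removes the alkynyl silyl group.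

**Step 10**
Reactants: 14 (1S,4R,5S,7S)-4-[(2S)-but-3-yn-2-yl]-1,8-dimethylspiro[4.5]dec-8-en-7-ol
Product: 15 (1S,4R,5S,7S)-4-[(2S)-but-3-yn-2-yl]-1,8-dimethylspiro[4.5]dec-8-en-7-yl 3-phenylpropanoate
Conditions: PhCH2CH2COCl, Et3N, DMAP (cat.), CH2Cl2, 0 °C to rt
Reagents that add atoms: 3-phenylpropanoyl chloride, O=C(Cl)CCc1ccccc1
Why: DMAP-catalysed acylation of the allylic alcohol proceeds with retention at C7.

**Step 11**
Reactants: 16 prop-2-yn-1-ol
Product: 18 (2Z)-3-iodo-2-methylprop-2-en-1-ol, via vinylmagnesium alkoxide 17 (not isolated)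
Conditions: MeMgBr (2.2 equiv), CuI (10 mol%), THF, −10 °C to rt; then I2, −20 °C
Reagents that add atoms: methylmagnesium bromide, C[Mg]Br; iodine, II
Why: hydroxyl-directed copper-catalysed anti-carbomagnesiation (Duboudin-type) places magnesium cis to CH2O, and iodinolysis with retention gives the (Z)-vinyl iodide.

**Step 12**
Reactants: 18 (2Z)-3-iodo-2-methylprop-2-en-1-ol
Product: 19 (2Z)-3-iodo-2-methylprop-2-enoic acid
Conditions: TEMPO (10 mol%), PhI(OAc)2 (2.2 equiv), MeCN/H2O, rt
Reagents that add atoms: water, O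
Why: TEMPO/PhI(OAc)2 oxidation takes the primary allylic alcohol through the aldehyde hydrate to the acid under near-neutral conditions that keep the (Z)-vinyl iodide.

**Step 13**
Reactants: 15 (1S,4R,5S,7S)-4-[(2S)-but-3-yn-2-yl]-1,8-dimethylspiro[4.5]dec-8-en-7-yl 3-phenylpropanoate; 19 (2Z)-3-iodo-2-methylprop-2-enoic acid
Product: 21 (1S,4R,5S,7S)-1,8-dimethyl-4-{(2S)-1-[(2Z)-4-methyl-5-oxofuran-2(5H)-ylidene]propan-2-yl}spiro[4.5]dec-8-en-7-yl 3-phenylpropanoate (CNP0260277.1), via enynoic acid 20 (not isolated)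
Conditions: Pd(PPh3)4 (5 mol%), CuI (10 mol%), Et3N, MeCN, rt
Reagents that add atoms: none
Why: tandem Sonogashira coupling/5-exo-dig lactonisation; the (Z)-enynoic acid 20 cyclises by anti addition of carboxylate and hydrogen across the alkyne, which gives the (Z)-ylidene butenolide (ring C), and Et3N does not epimerise the propargylic C2' centre.

**Compound list**
1 | (3S)-3,7-dimethylocta-1,6-diene [(S)-β-citronellene] | C=C[C@@H](C)CCC=C(C)C | starting material
2 | (3S)-3,7-dimethyloct-6-en-2-one | CC(=O)[C@@H](C)CCC=C(C)C | intermediate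
3 | (3S)-5-(5,5-dimethyl-1,2,4-trioxolan-3-yl)-3-methylpentan-2-one (secondary ozonide) | CC(=O)[C@@H](C)CCC1OOC(C)(C)O1 | intermediate
4 | (4S)-4-methyl-5-oxohexanal | CC(=O)[C@@H](C)CCC=O | intermediate
5 | (3S,6Z)-7-iodo-3-methyloct-6-en-2-one | CC(=O)[C@@H](C)CC/C=C(C)\I | intermediate
6 | (3S,6Z)-3,7-dimethyl-9-(trimethylsilyl)non-6-en-8-yn-2-one | CC(=O)[C@@H](C)CC/C=C(C)\C#C[Si](C)(C)C | intermediate
7 | (3S,6Z)-3,7-dimethyl-9-(trimethylsilyl)nona-1,6-dien-8-yn-2-yl trifluoromethanesulfonate | C=C(OS(=O)(=O)C(F)(F)F)[C@@H](C)CC/C=C(C)\C#C[Si](C)(C)C | intermediate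
8 | trimethyl[(3S,6Z)-3,7-dimethyl-2-methylidene-9-(trimethylsilyl)non-6-en-8-yn-1-yl]silane | C=C(C[Si](C)(C)C)[C@@H](C)CC/C=C(C)\C#C[Si](C)(C)C | intermediate
9 | (6S,9Z)-2,6,10-trimethyl-5-methylidene-12-(trimethylsilyl)dodeca-1,9-dien-11-yn-3-one | C=C(C)C(=O)CC(=C)[C@@H](C)CC/C=C(C)\C#C[Si](C)(C)C | intermediate
10 | 3-{[dichloro(methyl)aluminato]oxy}-4-methyl-1-[(2S,5Z)-6-methyl-8-(trimethylsilyl)oct-5-en-7-yn-2-yl]cyclohex-3-en-1-ylium (zwitterion) | C[Al-](Cl)(Cl)OC1=C(C)CC[C+](C1)[C@@H](C)CC/C=C(C)\C#C[Si](C)(C)C | intermediate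
11 | spiro[4.5]dec-7-ene propargylic cation/aluminium enolate zwitterion, ring carbons configured as in 12 | C[Si](C)(C)C#C[C+](C)[C@H]1CC[C@H](C)[C@@]12CCC(C)=C(O[Al-](C)(Cl)Cl)C2 | intermediate
12 | (1S,4R,5S)-1,8-dimethyl-4-[(2S)-4-(trimethylsilyl)but-3-yn-2-yl]spiro[4.5]dec-8-en-7-one | C[Si](C)(C)C#C[C@@H](C)[C@H]1CC[C@H](C)[C@@]12CC=C(C)C(=O)C2 | intermediate
13 | (1S,4R,5S,7S)-1,8-dimethyl-4-[(2S)-4-(trimethylsilyl)but-3-yn-2-yl]spiro[4.5]dec-8-en-7-ol | C[Si](C)(C)C#C[C@@H](C)[C@H]1CC[C@H](C)[C@@]12CC=C(C)[C@@H](O)C2 | intermediate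
14 | (1S,4R,5S,7S)-4-[(2S)-but-3-yn-2-yl]-1,8-dimethylspiro[4.5]dec-8-en-7-ol | C#C[C@@H](C)[C@H]1CC[C@H](C)[C@@]12CC=C(C)[C@@H](O)C2 | intermediate
15 | (1S,4R,5S,7S)-4-[(2S)-but-3-yn-2-yl]-1,8-dimethylspiro[4.5]dec-8-en-7-yl 3-phenylpropanoate | C#C[C@@H](C)[C@H]1CC[C@H](C)[C@@]12CC=C(C)[C@@H](OC(=O)CCc3ccccc3)C2 | intermediate
16 | prop-2-yn-1-ol | C#CCO | starting material
17 | bromomagnesium (2Z)-3-(bromomagnesio)-2-methylprop-2-en-1-olate | Br[Mg]/C=C(C)\CO[Mg]Br | intermediate
18 | (2Z)-3-iodo-2-methylprop-2-en-1-ol | OC/C(C)=C\I | intermediate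
19 | (2Z)-3-iodo-2-methylprop-2-enoic acid | OC(=O)/C(C)=C\I | intermediate
20 | (2Z,6S)-2-methyl-6-[the C4 substituent position of 15]hept-2-en-4-ynoic acid, i.e. 15 with (Z)-CH=C(CH3)CO2H on the alkyne terminus | OC(=O)/C(C)=C\C#C[C@@H](C)[C@H]1CC[C@H](C)[C@@]12CC=C(C)[C@@H](OC(=O)CCc3ccccc3)C2 | intermediate
21 | (1S,4R,5S,7S)-1,8-dimethyl-4-{(2S)-1-[(2Z)-4-methyl-5-oxofuran-2(5H)-ylidene]propan-2-yl}spiro[4.5]dec-8-en-7-yl 3-phenylpropanoate (CNP0260277.1) | CC1=C/C(=C/[C@@H](C)[C@H]2CC[C@H](C)[C@@]23CC=C(C)[C@@H](OC(=O)CCc2ccccc2)C3)OC1=O | target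

**Totals and risk**
Total step count: 13. Longest linear sequence: 11 (steps 1–10, then 13).

Steps most likely to fail: 8, 3 and 7.

*Step 8 (cascade).* This is the least certain step, for three reasons.
- The spiro epimer with the cationic carbon over C6H2 has no hydride donor and is lost, so the yield may not exceed about half; the two spirocyclisation modes are not obviously biased.
- The enolate carbon C8 could alkylate the propargylic cation to give a bicyclo[2.2.2]octanone instead of the hydride shift.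
- A 1,2-hydride shift from C1 in cation 10 could erode the C1 stereocentre.

Diastereomeric by-products should be separable, but the route depends on this step working at a useful level.

Fallback, setting out from 6 and coming back at 12: use the concerted counterpart, a thermal intramolecular ene reaction on a preformed ring A. Ketone 6 is converted with LiN(iPr)2/Me3SiCl at −78 °C into the kinetic trimethylsilyl enol ether F1. Mukaiyama–Michael addition of this to 3-methylbut-3-en-2-one (TiCl4, −78 °C) gives the 1,5-diketone F2. Aldol condensation (pyrrolidine, AcOH) closes the cyclohexenone F3. Et3N/tBuMe2SiOTf gives the through-conjugated silyloxy diene F4. Heating (toluene, 230 °C, sealed tube) makes the ring alkene bond to the enyne CH while the ring allylic hydrogen passes suprafacially to the enyne carbon, giving the spiro silyl dienol ether F5 with the same C4, C5 and C2' configurations. Aqueous HCl then DBU hydrolyses and conjugates this to 12.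

*Step 3 (iodo-olefination).* The α-iodo ylide often gives moderate yield and imperfect Z/E, and the 1,5-keto-aldehyde can self-condense under base.

Fallback, setting out from 4 and coming back at 6: Ramirez olefination (CBr4, PPh3, CH2Cl2, 0 °C) gives the 1,1-dibromoalkene F6. PdCl2(DPEphos)-catalysed coupling with Me2Zn replaces only the bromine trans to the chain and gives the (Z)-2-bromoalkene F7. Sonogashira coupling with ethynyltrimethylsilane (Pd(PPh3)4, CuI, iPr2NH, 50 °C) then gives 6.

*Step 7 (acylation).* The skipped enone 9 may conjugate to the divinyl ketone or begin to cyclise under TiCl4.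

Fallback, setting out from 8 and coming back at 9: Hosomi–Sakurai addition of 8 to methacrolein (TiCl4, CH2Cl2, −78 °C) gives the dienol F8, which buffered Dess–Martin periodinane (NaHCO3, CH2Cl2) oxidises to 9 without any Lewis acid present.

**Further compounds**
F1 | step 8 | trimethyl{[(3S,6Z)-3,7-dimethyl-9-(trimethylsilyl)nona-1,6-dien-8-yn-2-yl]oxy}silane | C=C(O[Si](C)(C)C)[C@@H](C)CC/C=C(C)\C#C[Si](C)(C)C
F2 | step 8 | (7S,10Z)-3,7,11-trimethyl-13-(trimethylsilyl)tridec-10-en-12-yne-2,6-dione (both C3 epimers) | CC(=O)C(C)CCC(=O)[C@@H](C)CC/C=C(C)\C#C[Si](C)(C)C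
F3 | step 8 | 6-methyl-3-[(2S,5Z)-6-methyl-8-(trimethylsilyl)oct-5-en-7-yn-2-yl]cyclohex-2-en-1-one | CC1CCC(=CC1=O)[C@@H](C)CC/C=C(C)\C#C[Si](C)(C)C
F4 | step 8 | tert-butyldimethyl({6-methyl-3-[(2S,5Z)-6-methyl-8-(trimethylsilyl)oct-5-en-7-yn-2-yl]cyclohexa-1,3-dien-1-yl}oxy)silane | CC1CC=C(C=C1O[Si](C)(C)C(C)(C)C)[C@@H](C)CC/C=C(C)\C#C[Si](C)(C)C
F5 | step 8 | tert-butyl({(1S,4R,5R)-1,8-dimethyl-4-[(2S)-4-(trimethylsilyl)but-3-yn-2-yl]spiro[4.5]deca-6,9-dien-7-yl}oxy)dimethylsilane | C[Si](C)(C)C#C[C@@H](C)[C@H]1CC[C@H](C)[C@@]12C=CC(C)C(O[Si](C)(C)C(C)(C)C)=C2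
F6 | step 3 | (3S)-7,7-dibromo-3-methylhept-6-en-2-one | CC(=O)[C@@H](C)CCC=C(Br)Br
F7 | step 3 | (3S,6Z)-7-bromo-3-methyloct-6-en-2-one | CC(=O)[C@@H](C)CC/C=C(C)\Br
F8 | step 7 | (6S,9Z)-2,6,10-trimethyl-5-methylidene-12-(trimethylsilyl)dodeca-1,9-dien-11-yn-3-ol (both C3 epimers) | C=C(C)C(O)CC(=C)[C@@H](C)CC/C=C(C)\C#C[Si](C)(C)C
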